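Time dropped out of my reckoning for this isothermal flask, since I counted the catalyst against the starting material consumed.

    starting material + enzyme ⇌ starting complex (K1 = 1700 M⁻¹, k1 = 120 M⁻¹ s⁻¹)
    second substrate + starting complex ⇌ ternary complex (K2 = 1100 M⁻¹, k2 = 4400 M⁻¹ s⁻¹)
    ternary complex → enzyme + product (k3 = 0.41 s⁻¹)
    enzyme → spent catalyst (k4 = 7.4 × 10⁻⁵ s⁻¹)

starting material 0.012 M; second substrate 0.0132 M; enzyme 1.2 µM

- the form that holds most of the catalyst when 20 % of the starting material are converted (enzyme / ternary complex / spent catalyst / starting complex)
- its share of the catalyst then

**Bare round.** I first let only free enzyme and ternary complex exist, with no reverse step and no decay. At 20 % conversion, [starting material] was 0.00960 M, so each enzyme was captured at 1.15 s⁻¹, while each ternary complex turned over at 0.41 s⁻¹. These two flows balance, so ternary complex held 73.8 % of the catalyst.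

**Adding complexes.** I then added the starting complex and both reverse steps. With [second substrate] at 0.0108 M, the ratio of ternary to starting complex was 10.8. The ternary share fell to 68.8 % of the working catalyst, which made ternary complex the resting state. Reversal of capture ran at 0.0706 s⁻¹ per starting complex against a forward flow of 4.42 s⁻¹, so I dropped it from the next step.

**Adding decay.** Each turnover in this flask passes once through free enzyme, which either captures starting material at the rate constant 120 M⁻¹ s⁻¹ times [starting material] or decays at 7.4 × 10⁻⁵ s⁻¹. With reversal of capture dropped, spent catalyst therefore gains the ratio of these two rates per starting material consumed, and that integrates in closed form: I reckoned [spent catalyst] as the decay constant over the capture constant, times the logarithm of [starting material] as charged over [starting material] now. I kept 0.617 µM as the loss scale, the enzyme spent each time [starting material] falls by a factor e. At 20 % conversion this gave 11.5 % of the catalyst spent, so ternary complex held 60.9 %.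

**The forecast.** The forecast said ternary complex at 60.7 %, against my 60.9 %, and opened with: “Treat the complexes as quasi-steady”.

**The result.** This flask gave ternary complex at 60.8 % after 2.02 h, with spent catalyst at 11.6 % of the catalyst charged. Used once more, the loss scale says the charge of 1.2 µM covers 1.94 factors of e, which gives an estimate of 14.3 % of the starting material left in this flask when the round ends. At 100 h, spent catalyst stood at >99.9 % and starting material at 15.2 %.

The constants are assumed; no experiment stands behind them.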